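Readings and results are calculated with made-up constants, and the scatter is random.

**The question.** Which flask holds the most L at 30 min, and how much?

| flask | Q | Z | remark | time |
|---|---|---|---|---|
| maple | 1 M | 0.11 equiv | run made earlier |  |
| oak | 1 M | 1.1 equiv | run made earlier |  |
| midnight | 1.0 M | 0.800 equiv |  | 30 min |
| noon | 1.0 M | 0.400 equiv |  | 30 min |
| dawn | 1.0 M | 0.200 equiv |  | 30 min |
| spring | 1.0 M | 1.60 equiv |  | 30 min |
| dusk | 1.0 M | 0.260 equiv |  | 30 min |

| maple: time / min | maple: L / % | oak: time / min | oak: L / % |
|---|---|---|---|
| 4.00 | 4.6 | 2.00 | 33.4 |
| 8.00 | 5.5 | 5.00 | 36.6 |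
| 12.0 | 4.1 | 10.0 | 39.1 |
| 15.0 | 3.6 | 15.0 | 39.6 |
| 20.0 | 5.7 | 20.0 | 37.7 |

(readings scatter by 1 percentage point)

- the flasks by amount of L, in percent of the Q charged, highest first, at 30 min (midnight / noon / dawn / spring / dusk)
- the amount of L, in percent of the Q charged of the flask you put first, at 30 min
- the amount of L, in percent of the Q charged of the flask you put last, at 30 min

**Flat readings.** Q becomes D, and Z adds reversibly to D to give L. In oak, L reads 33.4% at 2.00 min. The readings from 10.0 min on average 38.8% and stay flat within a scatter of 1 percentage point. I read this flatness as equilibrium: the forward rate, its constant times cZ times cD, equals the back rate, its constant times cL. I also assume that no Q remains, so cD plus cL equals the Q charged. Each new flask runs 30 min, longer than the last oak reading at 20.0 min, so I treat them the same way.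

**Even point.** Dividing the two rates gives cL/cD = cZ/cE, where cE is the back constant over the forward constant. The level case, cL equal to cD, is my zero. From the oak average I read cL 0.388 M, and from the balances cD 0.612 M and cZ 0.712 M. That reading gives the even point cE = 1.12 M, the free cZ at which cL equals cD. It is the dissociation constant of L. The maple readings average 4.70%, and the even point from oak gives 5.04% there.

**My reckoning.** For each flask I solve cL/(Q charged − cL) = (Z charged − cL)/cE. Spring has the largest Z charge and dawn the smallest. With Q the same, L follows the Z charge, so my order is spring, midnight, noon, dusk, dawn. I get 49.6% for spring and 8.95% for dawn.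

**The forecast.** Holding that “all flasks should be equilibrated by 30 min”, the forecast gives spring > midnight > noon > dusk > dawn, with 49% and 8.9%, slightly under my two values.

**The flask.** The flasks come out as spring > midnight > noon > dusk > dawn, with spring at 49.6% and dawn at 8.95%.

    Q → D (k = 0.0480 s⁻¹)
    Z + D ⇌ L (K = 0.890 L mol⁻¹, k = 0.00930 L mol⁻¹ s⁻¹)

In spring, free Z stands at 1.10 M beside the even point of 1.12 M read from oak, with L 49.6% and D 50.4%. The neighbour is spring with 1.7 M of Q at the same equivalents. The same equation gives 60.2% there. In that neighbour, free Z stands at 1.70 M, above the even point, with D 39.8% and L 60.2%.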